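The numbers in the tables are calculated for an exercise, noise included.

**Counting first.** Begin with a count, before any dynamics. In the proposed steps D turns L into E and X into J, using one Q each time, while Z holds part of D as G and L and X may turn into each other.

| flask | L | X | Q | D | Z | temperature | remark | time |
|---|---|---|---|---|---|---|---|---|
| delta | 20 mM | 20 mM | 1.2 equiv | 8.9 mol% | 3.4 mM | 60 °C | the very flask that is asked about, followed so far |  |
| eta | 20 mM | 20 mM | 0.60 equiv | 8.9 mol% | 3.4 mM | 45 °C | run made earlier |  |
| flask | 20 mM | 20 mM | 1.20 equiv | 8.9 mol% | 3.4 mM | 60 °C |  | 40 h |

- delta (time / h: E / %, L / %): 3.00: 27.8, 23.7; 8.00: 43.1, 18.5; 15.0: 51.8, 17.4; 25.0: 58.0, 18.1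
- eta (time / h: E / %, L / %): 10.0: 18.7, 33.7; 20.0: 22.9, 30.8; 30.0: 25.6, 29.0; 40.0: 27.6, 29.7

(readings scatter by 1 percentage point)

- midnight: at 40 h raise the temperature by 10 K, then wait 3.0 d
- autumn: at 40 h add Q, 50.0% of the amount charged, then wait 3.0 d
- spring: change nothing and wait 3.0 d more
- noon: at 40 h take out 90% of the E then present, then wait 3.0 d
- dusk: at 40 h add D, 100% of the amount charged, then wait 3.0 d

- D is single-handed; L and X are mirror images of each other, charged as a racemate, each of them at the stated concentration
- removed E is counted in
- steps that have been proposed: Q + D + L -> D + E; Q + D + X -> D + J; D + Z <-> G; L <-> X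
- additions bring no volume worth counting

* E, in percent of the L and X together first charged, at 40 h
* what to do for the largest gain in E; "none" if nothing gains more than 2 percentage points (midnight / autumn / spring / noon / dusk / none)
* E present, with what was taken out counted in, in percent of the L and X together first charged, after midnight
* E present, with what was taken out counted in, in percent of the L and X together first charged, after noon

**The ceiling.** Percentages count L and X together, so 1.20 equiv of Q on L is worth 60.0%. This is the Q ceiling, the E plus J that the charged Q can pay for. In the eta run the same count gives 30.0%, and E reads 27.6% at 40.0 h.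

**Two extremes.** Picture a frozen flask, where L and X never turn into each other: E stops at the charged L, 50.0%. Now picture a fast flask, where L and X flip instantly: E climbs to the ceiling, with Q as limiting reagent. The delta flask is not frozen, because E reads 58.0% at 25.0 h, above 50.0%. So you expect it to end near the ceiling, with some delay.

**The delay.** In the delta run L moved by 0.7 percentage points between 15.0 h and 25.0 h, and a reading carries 1 point. So replace L's curve by its mean, 17.8%. Q then falls pseudo-first-order, with one time constant. The gap to the ceiling reads 8.2 points, then 2 points, which gives 7.09 h, a rough value given that scatter. At 40 h the gap is 0.24 points, so my E is 59.8%, with the unread J counted as nothing. Heat, more D, waiting or removing E leave the ceiling where it is, and that gap is less than 2 points. Adding Q lifts the ceiling to 90.0%.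

**The forecast.** It says 59.2%, lower than mine, with autumn as best, 59.4% after midnight and 59.4% after noon. Its ground is that “the slowdown is Q running out rather than the catalyst dying”.

**The result.** The flask gives 58.5% at 40 h, and autumn is best, adding 29 points. After midnight E stands at 59.0%, and after noon, with what was taken out counted in, at 59.0%. The steps are these.

    Q + D + L → D + E (k = 200 /M²/min, Ea = 44.0 kJ/mol)
    Q + D + X → D + J (k = 2.20 /M²/min, Ea = 42.0 kJ/mol)
    D + Z ⇌ G, settled at all times (K = 150 /M, ΔH = −46.0 kJ/mol)
    L ⇌ X (k = 0.00120 /min, Ea = 114 kJ/mol)
    (constants at 60 °C)

**The neighbour.** With 1.04% of J, the asked flask holds 59.5% of E plus J against its ceiling of 60.0%, and 0.76% of its Q is left. The neighbouring flask, the same but charged with 0.720 equiv of Q, has a ceiling of 36.0%, lower than the frozen limit. It gives 35.5% of E and 0.511% of J at 40.0 h, with 0.053% of its Q left.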